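**Retrosynthetic overview**

1. The target is cut at C7–C8 of the O-hexadecyl chain (numbered from the ester oxygen) and at the two phenolic O–H bonds. C7=C8 is made by cross-metathesis of an oct-7-enyl ester with dec-1-ene, and the same flask then receives H2/Pd, which saturates the alkene and removes both benzyl ethers.
2. Enabling feature: C2–C15 of the hexadecyl chain is an unbranched run of CH2 groups with no heteroatom and no stereocentre. C7 and C8 lie six and seven carbons from the ester O and far from the 1,2-dihydroxybenzene ring, so the bond can be forged at the alkene oxidation level without geometric control and the unsaturation hydrogenated away.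
3. The ester C(=O)–O bond is made first, by lipase esterification of dihydrocaffeic acid with oct-7-en-1-ol; the two phenol oxygens on C3 and C4 of the benzene ring are then benzylated.
4. Ring order: no ring is built; the benzene ring is carried unchanged from dihydrocaffeic acid.

Key step: step 3

Remark: 3-(3,4-dihydroxyphenyl)propanoic acid, oct-7-en-1-ol and dec-1-ene are taken as commercial; alkene 6 is expected as an E/Z mixture and only the E isomer is drawn.

**Route**

Step 1
Reactants: 1 3-(3,4-dihydroxyphenyl)propanoic acid (dihydrocaffeic acid); 2 oct-7-en-1-ol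
Product: 3 oct-7-en-1-yl 3-(3,4-dihydroxyphenyl)propanoate
Conditions: Novozym 435 (immobilised Candida antarctica lipase B), 2 (3 equiv), 4 Å MS, hexane/2-butanone 3:1, 60 °C
Reagents that add atoms: none
Why: Lipase-catalysed esterification, the known enzymatic lipophilisation of hydroxyphenylpropanoic acids with fatty alcohols, should acylate only the primary alcohol with the aliphatic carboxyl group, because the phenols are not acceptors for the acyl-enzyme and the sieves remove water to pull the equilibrium.

Step 2
Reactants: 3 oct-7-en-1-yl 3-(3,4-dihydroxyphenyl)propanoate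
Product: 4 oct-7-en-1-yl 3-[3,4-bis(benzyloxy)phenyl]propanoate
Conditions: BnBr (2.4 equiv), K2CO3 (3 equiv), acetone, reflux, N2
Reagents that add atoms: benzyl bromide, BrCc1ccccc1
Why: Williamson ether synthesis, in which carbonate deprotonates both phenols and the phenoxides displace bromide from benzyl bromide by SN2, while the alkyl ester and the terminal alkene are inert to anhydrous carbonate; the benzyl ethers keep the catechol away from ruthenium and fall off in the hydrogenation stage of step 3.

Step 3
Reactants: 4 oct-7-en-1-yl 3-[3,4-bis(benzyloxy)phenyl]propanoate; 5 dec-1-ene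
Product: 7 hexadecyl 3-(3,4-dihydroxyphenyl)propanoate, via bis-benzyl hexadec-7-enyl ester 6 (not isolated)
Conditions: Hoveyda–Grubbs II (3 mol%), 5 (4 equiv), EtOAc, 45 °C, Ar sparge (−C2H4); then EtOH, 10% Pd/C, H2 (1 atm), rt, same flask
Reagents that add atoms: none
Why: Cross-metathesis by the Chauvin mechanism: the Ru alkylidene engages the terminal C=C of 4 and of 5 through ruthenacyclobutanes ([2+2]/retro-[2+2]), expels ethene and joins C7 of the ester chain to C2 of dec-1-ene (C8 of the product chain) as the internal alkene 6, which the Pd/C and H2 added to the same flask should saturate while hydrogenolysing both aryl benzyl ethers. The closest known reaction types are the cross-metathesis of two unhindered terminal (type I) olefins and one-pot metathesis/heterogeneous hydrogenation, with O-debenzylation under the same H2/Pd conditions being standard. No ring is closed and no stereocentre is formed, and the E/Z mixture of 6 is of no consequence because the double bond is erased. The selectivity needed is cross- over homo-coupling and the absence of double-bond migration: both partners are equilibrating type I olefins, so the excess of cheap 5 statistically channels 4 into 6, and the by-products after hydrogenation (octadecane, decane, the symmetrical C14 diester) differ strongly in polarity from 7. The ester, the arene and the benzyl ethers are inert to the Ru carbene, six methylenes insulate the alkene from the ester oxygen so no chelate can form, and the phosphine-free catalyst leaves no ligand that poisons palladium; the alkyl ester and the aromatic ring are not reduced at 1 atm and room temperature.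

**Compound list**

1 | 3-(3,4-dihydroxyphenyl)propanoic acid (dihydrocaffeic acid) | OC(=O)CCc1ccc(O)c(O)c1 | starting material
2 | oct-7-en-1-ol | OCCCCCCC=C | starting material
3 | oct-7-en-1-yl 3-(3,4-dihydroxyphenyl)propanoate | C=CCCCCCCOC(=O)CCc1ccc(O)c(O)c1 | intermediate
4 | oct-7-en-1-yl 3-[3,4-bis(benzyloxy)phenyl]propanoate | C=CCCCCCCOC(=O)CCc1ccc(OCc2ccccc2)c(OCc3ccccc3)c1 | intermediate
5 | dec-1-ene | C=CCCCCCCCC | starting material
6 | hexadec-7-en-1-yl 3-[3,4-bis(benzyloxy)phenyl]propanoate (E isomer drawn; E/Z mixture expected; not isolated) | CCCCCCCC/C=C/CCCCCCOC(=O)CCc1ccc(OCc2ccccc2)c(OCc3ccccc3)c1 | intermediate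
7 | hexadecyl 3-(3,4-dihydroxyphenyl)propanoate | CCCCCCCCCCCCCCCCOC(=O)CCc1ccc(O)c(O)c1 | target

**Summary**

Total step count: 3
Longest linear sequence: 3 steps (1 → 3 → 4 → 7)

**Steps most likely to fail**

1. Step 3. Ruthenium hydride formed by catalyst decay may migrate the double bond in 4, 5 or 6 before metathesis is complete, which would put chain-length homologues into the product that cannot be separated from 7 after hydrogenation; statistical homo-coupling may also hold back conversion. Fallback, setting out from 4 and returning at 7: oxidative cleavage of the terminal alkene of 4 (cat. OsO4, NaIO4, 2,6-lutidine, dioxane/H2O) should give 7-oxoheptyl 3-[3,4-bis(benzyloxy)phenyl]propanoate F1. Wittig olefination of F1 with nonylidene(triphenyl)phosphorane F2, generated in the flask from commercial nonyltriphenylphosphonium bromide and NaHMDS in THF at −78 °C, should form the same C7=C8 bond with the chain length fixed by the two partners and give (Z)-hexadec-7-en-1-yl 3-[3,4-bis(benzyloxy)phenyl]propanoate F3. Hydrogenation of F3 (H2, 10% Pd/C, EtOAc/EtOH, rt) should saturate the alkene and remove both benzyl groups to give 7.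

2. Step 1. The esterification may stall at partial conversion because water builds up on the enzyme support or the polar acid dissolves poorly in the apolar medium. Fallback, setting out from 1 and returning at 4 (it also replaces step 2): exhaustive benzylation of 1 (BnBr, K2CO3, DMF) should give benzyl 3-[3,4-bis(benzyloxy)phenyl]propanoate F4. Saponification (LiOH, THF/H2O) should give 3-[3,4-bis(benzyloxy)phenyl]propanoic acid F5, and carbodiimide esterification of F5 with 2 (EDC·HCl, DMAP, CH2Cl2) should give 4.

3. Step 2. The catecholate may be oxidised by traces of air under the basic conditions, or the alkylation may stop at the mono-benzyl stage or divert to C-benzylation of the electron-rich ring. Fallback, setting out from 3 and returning at 7: silylation under near-neutral conditions (TBSCl, imidazole, DMF) should give oct-7-en-1-yl 3-[3,4-bis(tert-butyldimethylsilyloxy)phenyl]propanoate F6. The same cross-metathesis with 5 (Hoveyda–Grubbs II, EtOAc, 45 °C) should give hexadec-7-en-1-yl 3-[3,4-bis(tert-butyldimethylsilyloxy)phenyl]propanoate F7 in the flask, and hydrogenation there (H2, Pd/C), which leaves aryl silyl ethers intact, should give hexadecyl 3-[3,4-bis(tert-butyldimethylsilyloxy)phenyl]propanoate F8. Cleavage of the two phenolic silyl ethers of F8 with KHF2 in MeOH at rt, which does not touch the alkyl ester, should give 7.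

**Further compounds**

F1 | step 3 | 7-oxoheptyl 3-[3,4-bis(benzyloxy)phenyl]propanoate | O=CCCCCCCOC(=O)CCc1ccc(OCc2ccccc2)c(OCc3ccccc3)c1
F2 | step 3 | nonylidene(triphenyl)phosphorane | CCCCCCCCC=P(c1ccccc1)(c1ccccc1)c1ccccc1
F3 | step 3 | (Z)-hexadec-7-en-1-yl 3-[3,4-bis(benzyloxy)phenyl]propanoate | CCCCCCCC/C=C\CCCCCCOC(=O)CCc1ccc(OCc2ccccc2)c(OCc3ccccc3)c1
F4 | step 1 | benzyl 3-[3,4-bis(benzyloxy)phenyl]propanoate | O=C(CCc1ccc(OCc2ccccc2)c(OCc3ccccc3)c1)OCc1ccccc1
F5 | step 1 | 3-[3,4-bis(benzyloxy)phenyl]propanoic acid | OC(=O)CCc1ccc(OCc2ccccc2)c(OCc3ccccc3)c1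
F6 | step 2 | oct-7-en-1-yl 3-[3,4-bis(tert-butyldimethylsilyloxy)phenyl]propanoate | C=CCCCCCCOC(=O)CCc1ccc(O[Si](C)(C)C(C)(C)C)c(O[Si](C)(C)C(C)(C)C)c1
F7 | step 2 | hexadec-7-en-1-yl 3-[3,4-bis(tert-butyldimethylsilyloxy)phenyl]propanoate (E isomer drawn; E/Z mixture expected; not isolated) | CCCCCCCC/C=C/CCCCCCOC(=O)CCc1ccc(O[Si](C)(C)C(C)(C)C)c(O[Si](C)(C)C(C)(C)C)c1
F8 | step 2 | hexadecyl 3-[3,4-bis(tert-butyldimethylsilyloxy)phenyl]propanoate | CCCCCCCCCCCCCCCCOC(=O)CCc1ccc(O[Si](C)(C)C(C)(C)C)c(O[Si](C)(C)C(C)(C)C)c1
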